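**Retrosynthetic overview**

- Both prenyl CH2 carbons of the target sit ortho to a phenol: C5 of ring A lies next to the C4 hydroxyl (and para to the C2 hydroxyl), and C2′ of ring B lies next to the C3′ hydroxyl and the ketone. Each is therefore cut at its CH2–CH bond, giving bis(methoxymethyl) triphenol 16 and two molecules of alkenylboronic acid 17; every ArCH2OMe/ortho-OH pair is a latent ortho-quinone methide.
- 16 comes from tris(MOM) ketone 15, which comes from carbinol 14, made by adding the ring B aryllithium (from bromide 11) to ring A aldehyde 7.
- 7 comes from 4,6-dibromoresorcinol by two successive bromine–lithium exchanges (MOMCl as C1 electrophile, then DMF). 11 comes from 3-bromophenol by lithiation between Br and OMOM and a MOMCl quench.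
- No ring is formed. Both benzene rings are bought, the carbonyl bridge is built first, and the two prenyl groups are completed last.

Key step: step 9

Remark: in step 9 the ring A site is assumed to ionise first, since it is activated by both the C4 and the C2 hydroxyl; the order does not change the product. Compounds 6, 13 and 14 are racemic and their stereocentre is removed before the target.

**Route**

Step 1
Reactants: 1 4,6-dibromoresorcinol
Product: 2 1,5-dibromo-2,4-bis(methoxymethoxy)benzene
Conditions: MOMCl, K2CO3, acetone, 0 °C → rt
Reagents that add atoms: chloromethyl methyl ether, COCCl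
Why: Williamson-type O-alkylation of the two acidic phenols with the α-chloro ether gives the bis(MOM) acetal, which tolerates the organolithium steps that follow.

Step 2
Reactants: 2 1,5-dibromo-2,4-bis(methoxymethoxy)benzene
Product: 4 1-bromo-5-(methoxymethyl)-2,4-bis(methoxymethoxy)benzene, via aryllithium 3 (not isolated)
Conditions: n-BuLi (1.0 equiv), THF, −78 °C; then MOMCl (freshly distilled), −78 → 0 °C
Reagents that add atoms: chloromethyl methyl ether, COCCl
Why: Bromine–lithium exchange at one of the two equivalent bromines should stop at the monolithio stage because a second exchange on an aryllithium is much slower, and SN2 C-alkylation of the aryllithium by the α-chloro ether gives the benzylic methyl ether.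

Step 3
Reactants: 4 1-bromo-5-(methoxymethyl)-2,4-bis(methoxymethoxy)benzene
Product: 7 5-(methoxymethyl)-2,4-bis(methoxymethoxy)benzaldehyde, via aryllithium 5 (not isolated), via lithium hemiaminal alkoxide 6 (not isolated)
Conditions: n-BuLi, THF, −78 °C; then DMF, −78 → 0 °C; then H2O
Reagents that add atoms: N,N-dimethylformamide, CN(C)C=O
Why: Bromine–lithium exchange followed by Bouveault formylation with DMF installs the aldehyde; the tetrahedral adduct prevents over-addition and collapses on aqueous work-up.

Step 4
Reactants: 8 3-bromophenol
Product: 9 1-bromo-3-(methoxymethoxy)benzene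
Conditions: MOMCl, K2CO3, acetone, rt
Reagents that add atoms: chloromethyl methyl ether, COCCl
Why: Williamson-type O-alkylation of the phenol gives the MOM ether that will direct the next metalation.

Step 5
Reactants: 9 1-bromo-3-(methoxymethoxy)benzene
Product: 11 1-bromo-2-(methoxymethyl)-3-(methoxymethoxy)benzene, via aryllithium 10 (not isolated)
Conditions: LiN(i-Pr)2 (LDA, commercial solution), THF, −78 °C; then MOMCl, −78 °C, slow warming to rt
Reagents that add atoms: chloromethyl methyl ether, COCCl
Why: Directed ortho-metalation with the amide base removes the most acidic hydrogen, at C2 between bromine and the MOM ether, without bromine–lithium exchange, and the aryllithium is C-alkylated by the α-chloro ether at low temperature before it can lose LiBr.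

Step 6
Reactants: 11 1-bromo-2-(methoxymethyl)-3-(methoxymethoxy)benzene; 7 5-(methoxymethyl)-2,4-bis(methoxymethoxy)benzaldehyde
Product: 14 [5-(methoxymethyl)-2,4-bis(methoxymethoxy)phenyl][2-(methoxymethyl)-3-(methoxymethoxy)phenyl]methanol (racemic), via aryllithium 12 (not isolated), via lithium alkoxide 13 (not isolated)
Conditions: 11, n-BuLi, THF, −78 °C; then 7, −78 → 0 °C; then H2O
Reagents that add atoms: none
Why: Bromine–lithium exchange and 1,2-addition of the chelated aryllithium to the non-enolisable aldehyde give the diarylmethanol; the new stereocentre is formed racemic and is erased in step 7.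

Step 7
Reactants: 14 [5-(methoxymethyl)-2,4-bis(methoxymethoxy)phenyl][2-(methoxymethyl)-3-(methoxymethoxy)phenyl]methanol
Product: 15 [5-(methoxymethyl)-2,4-bis(methoxymethoxy)phenyl][2-(methoxymethyl)-3-(methoxymethoxy)phenyl]methanone
Conditions: DMP, CH2Cl2, 0 °C → rt
Reagents that add atoms: none
Why: Dess–Martin oxidation of the doubly benzylic secondary alcohol gives the diaryl ketone under near-neutral conditions that leave the MOM acetals and the benzylic methyl ethers intact.

Step 8
Reactants: 15 [5-(methoxymethyl)-2,4-bis(methoxymethoxy)phenyl][2-(methoxymethyl)-3-(methoxymethoxy)phenyl]methanone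
Product: 16 [2,4-dihydroxy-5-(methoxymethyl)phenyl][3-hydroxy-2-(methoxymethyl)phenyl]methanone
Conditions: HCl (1.25 M in MeOH), MeOH, 0 °C → rt
Reagents that add atoms: none
Why: Acid-catalysed acetal methanolysis removes the three aryl MOM groups as dimethoxymethane, and methanol as solvent makes any acid-induced exchange at the two benzylic methyl ethers degenerate, so they are retained.

Step 9
Reactants: 16 [2,4-dihydroxy-5-(methoxymethyl)phenyl][3-hydroxy-2-(methoxymethyl)phenyl]methanone; 17 2-methylprop-1-enylboronic acid
Product: 21 cudraphenone B, via ring A ortho-quinone methide 18 (not isolated), via monoprenyl ketone 19 (not isolated), via ring B ortho-quinone methide 20 (not isolated)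
Conditions: 17 (5 equiv), 4 Å MS, PhMe (0.02 M), 110 °C, sealed tube; then H2O, rt
Reagents that add atoms: none
Why: Proposed new method: with water and methanol taken up by the sieves, 17 (or its boroxine) esterifies the C4 and C3′ hydroxyls, the neighbouring benzylic methoxy oxygen coordinates to boron, and heterolysis of the benzylic C–O bond passes methoxide to boron and leaves an ortho-quinone methide (18, then 20) whose oxygen carries a methoxy(hydroxy)alkenylborate. The alkenyl group then shifts with its boron-bound carbon to the exocyclic CH2 through a six-membered cyclic transition state, which restores the arene and forms the CH2–CH bond of each prenyl group; water at the end hydrolyses the aryl borates. The closest known reaction type is the 1,4-addition of alkenylboronates to ortho-quinone methides generated in situ from ortho-hydroxybenzyl ethers, which is established for secondary, aryl-stabilised benzylic ethers but not for primary methoxymethyl groups, for a methide flanked by an acyl group, or for two sites in one substrate. No ring is closed and no stereocentre is formed; the alkene of 17 carries two identical methyl groups, so no alkene geometry is at stake. The step needs C–C bond formation at the methide carbon through the ipso carbon of the alkenyl group, in preference to oligomerisation of the quinone methides, capture of the ring B methide by the ketone oxygen, or addition to the ketone; delivery from boron held on the adjacent phenol oxygen, high dilution and the low electrophilicity of the hydrogen-bonded diaryl ketone should secure this. Five equivalents of 17 are used because the C2 hydroxyl and the ketone oxygen are expected to hold one equivalent as a six-membered boron chelate, and on ring A ionisation assisted by the para C2 hydroxyl leads to the same product.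

**Compound list**

1 | 4,6-dibromoresorcinol | Oc1cc(O)c(Br)cc1Br | starting material
2 | 1,5-dibromo-2,4-bis(methoxymethoxy)benzene | COCOc1cc(OCOC)c(Br)cc1Br | intermediate
3 | [5-bromo-2,4-bis(methoxymethoxy)phenyl]lithium | [Li]c1cc(Br)c(OCOC)cc1OCOC | intermediate
4 | 1-bromo-5-(methoxymethyl)-2,4-bis(methoxymethoxy)benzene | COCc1cc(Br)c(OCOC)cc1OCOC | intermediate
5 | [5-(methoxymethyl)-2,4-bis(methoxymethoxy)phenyl]lithium | [Li]c1cc(COC)c(OCOC)cc1OCOC | intermediate
6 | lithium (dimethylamino)[5-(methoxymethyl)-2,4-bis(methoxymethoxy)phenyl]methanolate (racemic) | [Li]OC(N(C)C)c1cc(COC)c(OCOC)cc1OCOC | intermediate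
7 | 5-(methoxymethyl)-2,4-bis(methoxymethoxy)benzaldehyde | COCc1cc(C=O)c(OCOC)cc1OCOC | intermediate
8 | 3-bromophenol | Oc1cccc(Br)c1 | starting material
9 | 1-bromo-3-(methoxymethoxy)benzene | COCOc1cccc(Br)c1 | intermediate
10 | [2-bromo-6-(methoxymethoxy)phenyl]lithium | [Li]c1c(Br)cccc1OCOC | intermediate
11 | 1-bromo-2-(methoxymethyl)-3-(methoxymethoxy)benzene | COCOc1cccc(Br)c1COC | intermediate
12 | [2-(methoxymethyl)-3-(methoxymethoxy)phenyl]lithium | [Li]c1cccc(OCOC)c1COC | intermediate
13 | lithium [5-(methoxymethyl)-2,4-bis(methoxymethoxy)phenyl][2-(methoxymethyl)-3-(methoxymethoxy)phenyl]methanolate (racemic) | [Li]OC(c1cccc(OCOC)c1COC)c1cc(COC)c(OCOC)cc1OCOC | intermediate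
14 | [5-(methoxymethyl)-2,4-bis(methoxymethoxy)phenyl][2-(methoxymethyl)-3-(methoxymethoxy)phenyl]methanol (racemic) | OC(c1cccc(OCOC)c1COC)c1cc(COC)c(OCOC)cc1OCOC | intermediate
15 | [5-(methoxymethyl)-2,4-bis(methoxymethoxy)phenyl][2-(methoxymethyl)-3-(methoxymethoxy)phenyl]methanone | O=C(c1cccc(OCOC)c1COC)c1cc(COC)c(OCOC)cc1OCOC | intermediate
16 | [2,4-dihydroxy-5-(methoxymethyl)phenyl][3-hydroxy-2-(methoxymethyl)phenyl]methanone | COCc1cc(C(=O)c2cccc(O)c2COC)c(O)cc1O | intermediate
17 | 2-methylprop-1-enylboronic acid | CC(C)=CB(O)O | starting material
18 | 3-hydroxy-4-[3-hydroxy-2-(methoxymethyl)benzoyl]-6-methylidenecyclohexa-2,4-dien-1-one (ring A ortho-quinone methide, present as its O-bound borate complex; SMILES of the free quinone methide) | C=C1C=C(C(=O)c2cccc(O)c2COC)C(O)=CC1=O | intermediate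
19 | [2,4-dihydroxy-5-(3-methylbut-2-enyl)phenyl][3-hydroxy-2-(methoxymethyl)phenyl]methanone | CC(C)=CCc1cc(C(=O)c2cccc(O)c2COC)c(O)cc1O | intermediate
20 | 5-[2,4-dihydroxy-5-(3-methylbut-2-enyl)benzoyl]-6-methylidenecyclohexa-2,4-dien-1-one (ring B ortho-quinone methide, present as its O-bound borate complex; SMILES of the free quinone methide) | C=C1C(=O)C=CC=C1C(=O)c1cc(CC=C(C)C)c(O)cc1O | intermediate
21 | cudraphenone B, [2,4-dihydroxy-5-(3-methylbut-2-enyl)phenyl][3-hydroxy-2-(3-methylbut-2-enyl)phenyl]methanone | CC(C)=CCc1cc(C(=O)c2cccc(O)c2CC=C(C)C)c(O)cc1O | target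

**Step count**

Total steps: 9. Longest linear sequence: 7 (steps 1, 2, 3, 6, 7, 8, 9).

**Steps most likely to fail**

1. Step 9. The neutral aryl boronate may not ionise the primary benzylic methyl ethers at a practical temperature. If it does, the quinone methides may be consumed by oligomerisation, or by capture of the ring B methide by the ketone oxygen, faster than the alkenyl group is transferred.
Fallback (known chemistry; the prenyl groups are introduced as prenyl bromide on arylcopper reagents before the ketone is assembled): it sets out from dibromide 2 and MOM ether 9 and comes back to the route at 21. Bromine–lithium exchange on 2 (n-BuLi, THF, −78 °C), transmetalation with CuBr·SMe2 and allylation with 1-bromo-3-methylbut-2-ene should give 1-bromo-2,4-bis(methoxymethoxy)-5-(3-methylbut-2-enyl)benzene F1. A second exchange and DMF should give 2,4-bis(methoxymethoxy)-5-(3-methylbut-2-enyl)benzaldehyde F2. Lithiation of 9 with LiN(i-Pr)2 at −78 °C, CuBr·SMe2 and the same allylic bromide should give 1-bromo-3-(methoxymethoxy)-2-(3-methylbut-2-enyl)benzene F3. Exchange on F3 and addition to F2 should give [2,4-bis(methoxymethoxy)-5-(3-methylbut-2-enyl)phenyl][3-(methoxymethoxy)-2-(3-methylbut-2-enyl)phenyl]methanol F4. Dess–Martin oxidation should give [2,4-bis(methoxymethoxy)-5-(3-methylbut-2-enyl)phenyl][3-(methoxymethoxy)-2-(3-methylbut-2-enyl)phenyl]methanone F5. Brief treatment with dilute HCl in MeOH at rt, kept short to avoid chroman formation from the ortho-prenylphenols, should then give 21.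

2. Step 8. Once the phenols are free, the acid may ionise the activated benzylic methyl ethers. The result would be Friedel–Crafts oligomerisation onto the electron-rich ring A, or on ring B closure of the benzylic cation onto the ketone oxygen, before acetal cleavage is complete.
Fallback (the acetals are exchanged for silyl ethers under aprotic, base-buffered conditions and the phenols are released by neutral hydrolysis): it sets out from 15 and comes back at 16. TMSOTf and 2,2′-bipyridyl in CH2Cl2 at 0 °C should convert the three aryl MOM ethers into silyl ethers, giving [5-(methoxymethyl)-2,4-bis(trimethylsilyloxy)phenyl][2-(methoxymethyl)-3-(trimethylsilyloxy)phenyl]methanone F6. Addition of water at 0 °C then hydrolyses the aryl silyl ethers to 16.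

3. Step 5. The ortho-lithiated bromoarene may lose LiBr (aryne formation) or undergo bromine migration faster than it is C-alkylated by the chloro ether.
Fallback (the carbon is introduced by a fast formylation and then reduced and O-methylated): it sets out from 9 and comes back at 11. LiN(i-Pr)2 in THF at −78 °C followed by DMF should give 2-bromo-6-(methoxymethoxy)benzaldehyde F7. NaBH4 in MeOH at 0 °C should give [2-bromo-6-(methoxymethoxy)phenyl]methanol F8. NaH and MeI in THF at 0 °C should then give 11.

**Further compounds**

F1 | step 9 | 1-bromo-2,4-bis(methoxymethoxy)-5-(3-methylbut-2-enyl)benzene | CC(C)=CCc1cc(Br)c(OCOC)cc1OCOC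
F2 | step 9 | 2,4-bis(methoxymethoxy)-5-(3-methylbut-2-enyl)benzaldehyde | CC(C)=CCc1cc(C=O)c(OCOC)cc1OCOC
F3 | step 9 | 1-bromo-3-(methoxymethoxy)-2-(3-methylbut-2-enyl)benzene | CC(C)=CCc1c(Br)cccc1OCOC
F4 | step 9 | [2,4-bis(methoxymethoxy)-5-(3-methylbut-2-enyl)phenyl][3-(methoxymethoxy)-2-(3-methylbut-2-enyl)phenyl]methanol (racemic) | CC(C)=CCc1cc(C(O)c2cccc(OCOC)c2CC=C(C)C)c(OCOC)cc1OCOC
F5 | step 9 | [2,4-bis(methoxymethoxy)-5-(3-methylbut-2-enyl)phenyl][3-(methoxymethoxy)-2-(3-methylbut-2-enyl)phenyl]methanone | CC(C)=CCc1cc(C(=O)c2cccc(OCOC)c2CC=C(C)C)c(OCOC)cc1OCOC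
F6 | step 8 | [5-(methoxymethyl)-2,4-bis(trimethylsilyloxy)phenyl][2-(methoxymethyl)-3-(trimethylsilyloxy)phenyl]methanone | COCc1cc(C(=O)c2cccc(O[Si](C)(C)C)c2COC)c(O[Si](C)(C)C)cc1O[Si](C)(C)C
F7 | step 5 | 2-bromo-6-(methoxymethoxy)benzaldehyde | COCOc1cccc(Br)c1C=O
F8 | step 5 | [2-bromo-6-(methoxymethoxy)phenyl]methanol | COCOc1cccc(Br)c1CO
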